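**Retrosynthetic overview**

1. The target is cut at the ring-D ester (acid 46) and at the ring-A diosphenol, which comes from an acetonide-protected cis-diol by double oxidation and enolisation.
2. Ring B (eight-membered) is closed by an intramolecular Nozaki–Hiyama–Kishi addition of a 2-alkenyl triflate to the ring-A ketone, which creates the tertiary carbinol and the exocyclic methylene together. The two halves are joined before that by enolate alkylation with a (Z)-allylic chloride whose geometry is fixed in a temporary seven-membered RCM lactone.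
3. Ring D is made in one pot from a bicyclic cyclopropanol and 3-methylbutanoyl chloride by C–C cleavage, homoenolate acylation and aldol condensation. A CBS reduction and a hydroxyl-directed hydrogenation then set the carbinol, the isopropyl-bearing carbon and the trans ring fusion.
4. Ring C comes from a catalytic asymmetric Diels–Alder reaction. Order of ring formation: C, cyclopropane, D, temporary lactone, A (attached ready-made from a D-ribose-derived enone), B.
5. Enabling feature: in ring D the oxygen-bearing carbon C2 is flanked by the CH2 (C1) on the quaternary C7a–CH3 and by the isopropyl-bearing C3 next to the ring-fusion carbon C3a. At the ketone level this is a cyclopentenone, i.e. the dehydrated 1,4-diketone (ring-C ketone at C3a, ketone at C2). That diketone is the acylation product of the homoenolate set free when the C3a–C1 bond of a 1-hydroxybicyclo[4.1.0]heptane (ring C plus the cyclopropane C3a–C7a–C1) is cleaved.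

Key step: step 5

Assumption: the sense of induction in step 2 follows the accepted model for this catalyst class; if it proves opposite, the antipodal catalyst is used and nothing else changes.

Remark: hydrindane intermediates carry indene locants (C1 = ring-D CH2, C2 = oxygenated carbon, C3 = isopropyl carbon, C3a and C7a = ring fusion, C5 = ester-bearing carbon, C6 = acetyl-bearing carbon).

**Route**

Step 1
Reactants: 1 3-methylbut-3-en-2-one
Product: 2 2-[(tert-butyldimethylsilyl)oxy]-3-methylbuta-1,3-diene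
Conditions: TBSOTf, Et3N, CH2Cl2, 0 °C
Reagents that add atoms: tert-butyldimethylsilyl triflate, CC(C)(C)[Si](C)(C)OS(=O)(=O)C(F)(F)F
Why: Soft enolisation and O-silylation of an enone whose only enolisable position is the methyl group should give the 2-siloxydiene, with no stereocentre formed.

Step 2
Reactants: 2 2-[(tert-butyldimethylsilyl)oxy]-3-methylbuta-1,3-diene; 3 methyl (E)-4-oxopent-2-enoate
Product: 4 methyl (1S,6S)-6-acetyl-3-[(tert-butyldimethylsilyl)oxy]-4-methylcyclohex-3-ene-1-carboxylate
Conditions: (S)-B-(o-tolyl)diphenylprolinol oxazaborolidine·HNTf2 (10 mol %), CH2Cl2, −78 °C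
Reagents that add atoms: none
Why: Catalytic asymmetric Diels–Alder reaction in which the chiral oxazaborolidinium binds the ketone, so the siloxy-activated diene terminus bonds to the carbon β to the ketone (acetyl para to the siloxy group), the trans relation comes from the (E)-dienophile and the absolute configuration at C1 and C6 from the catalyst.

Step 3
Reactants: 4 methyl (1S,6S)-6-acetyl-3-[(tert-butyldimethylsilyl)oxy]-4-methylcyclohex-3-ene-1-carboxylate
Product: 5 methyl 4-acetyl-1-[(tert-butyldimethylsilyl)oxy]-6-methylbicyclo[4.1.0]heptane-3-carboxylate (cyclopropane CH2 cis to the acetyl group, trans to the ester)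
Conditions: Et2Zn, CH2I2, the enantiomer of N-Boc-Val-Pro-OMe (D,D or L,L) that gives 5, CH2Cl2, −40 to 0 °C
Reagents that add atoms: diiodomethane, ICI
Why: Simmons–Smith cyclopropanation (Furukawa variant with a chiral dipeptide ligand) of the electron-rich tetrasubstituted silyl enol ether; the substrate has no facial bias of its own (both ring substituents equatorial), so C1 and C6 are set by the reagent, and the minor isomer is a diastereomer that is removed by chromatography, so the enantiopurity from step 2 is kept.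

Step 4
Reactants: 5 methyl 4-acetyl-1-[(tert-butyldimethylsilyl)oxy]-6-methylbicyclo[4.1.0]heptane-3-carboxylate
Product: 6 methyl 4-acetyl-1-hydroxy-6-methylbicyclo[4.1.0]heptane-3-carboxylate
Conditions: TBAF, AcOH, THF, 0 °C
Reagents that add atoms: none
Why: Buffered fluoride desilylation should free the cyclopropanol without the base-induced ring opening that unbuffered fluoride would cause; no stereocentre changes.

Step 5
Reactants: 6 methyl 4-acetyl-1-hydroxy-6-methylbicyclo[4.1.0]heptane-3-carboxylate; 7 3-methylbutanoyl chloride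
Product: 11 methyl (5S,6S,7aS)-6-acetyl-7a-methyl-2-oxo-3-(propan-2-yl)-2,4,5,6,7,7a-hexahydro-1H-indene-5-carboxylate, via zinc homoenolate 8 (not isolated), via triketone 9 (not isolated), via aldol adduct 10 (not isolated)
Conditions: Et2Zn, THF, 0 °C; Pd(PPh3)4 (5 mol %), 7, 40 °C; then NaOMe, MeOH, 40 °C
Reagents that add atoms: none
Why: Et2Zn deprotonates the cyclopropanol and the zinc cyclopropoxide opens at the bond between the carbinol carbon and the cyclopropane CH2 to the β-zincio ketone 8, which is acylated through an acylpalladium species (oxidative addition of 7 to zerovalent palladium, transmetalation, reductive elimination) to the 1,4-diketone 9; the closest precedent is the palladium-catalysed C-acylation of cyclopropanols and siloxycyclopropanes to 1,4-diketones. Methoxide then enolises the new ketone on its isobutyl side, the enolate adds to the ring ketone (aldol adduct 10) and water is lost to give the conjugated cyclopentenone 11, the classical 1,4-diketone cyclopentenone annulation. Ring D is therefore closed by an intermolecular C–C bond at its CH2 carbon followed by an intramolecular aldol condensation at the ring-fusion carbon. No new stereocentre is formed: the quaternary C7a keeps the configuration from step 3 because none of its bonds is broken, and C5 and C6 stay trans-diequatorial. The step needs site-selective cyclopropane cleavage (secured by formation of the primary rather than the tertiary carbon–zinc bond), C- rather than O-acylation (secured by the palladium cycle) and the right aldol mode (only this one can dehydrate to a conjugated enone, so the reversible bridged aldols drain into it; the temperature is kept low to avoid Claisen condensation of the acetyl group onto the ester).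

Step 6
Reactants: 11 methyl (5S,6S,7aS)-6-acetyl-7a-methyl-2-oxo-3-(propan-2-yl)-2,4,5,6,7,7a-hexahydro-1H-indene-5-carboxylate
Product: 12 methyl (5S,6S,7aS)-7a-methyl-6-(2-methyl-1,3-dioxolan-2-yl)-2-oxo-3-(propan-2-yl)-2,4,5,6,7,7a-hexahydro-1H-indene-5-carboxylate
Conditions: Me3SiOCH2CH2OSiMe3, Me3SiOTf (cat.), CH2Cl2, −78 to −20 °C
Reagents that add atoms: 1,2-bis(trimethylsilyloxy)ethane, C[Si](C)(C)OCCO[Si](C)(C)C
Why: Silyl-triflate-catalysed ketalisation is selective for the saturated methyl ketone over the hindered conjugated cyclopentenone, which masks the acetyl group for the two reductions that follow.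

Step 7
Reactants: 12 methyl (5S,6S,7aS)-7a-methyl-6-(2-methyl-1,3-dioxolan-2-yl)-2-oxo-3-(propan-2-yl)-2,4,5,6,7,7a-hexahydro-1H-indene-5-carboxylate
Product: 13 methyl (2R,5S,6S,7aS)-2-hydroxy-7a-methyl-6-(2-methyl-1,3-dioxolan-2-yl)-3-(propan-2-yl)-2,4,5,6,7,7a-hexahydro-1H-indene-5-carboxylate
Conditions: (S)-Me-CBS oxazaborolidine, catecholborane, toluene, −78 to −40 °C
Reagents that add atoms: none
Why: CBS reduction of the enone (alkenyl arm as the large group, CH2 as the small one) should give the (2R)-allylic alcohol with the hydroxyl on the face opposite the angular methyl under reagent control, against the modest substrate bias.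

Step 8
Reactants: 13 methyl (2R,5S,6S,7aS)-2-hydroxy-7a-methyl-6-(2-methyl-1,3-dioxolan-2-yl)-3-(propan-2-yl)-2,4,5,6,7,7a-hexahydro-1H-indene-5-carboxylate
Product: 14 methyl (2R,3R,3aS,5S,6S,7aS)-2-hydroxy-7a-methyl-6-(2-methyl-1,3-dioxolan-2-yl)-3-(propan-2-yl)octahydro-1H-indene-5-carboxylate (trans ring fusion)
Conditions: [Ir(cod)(PCy3)(py)]PF6 (15 mol %), H2 (1 atm), CH2Cl2, rt
Reagents that add atoms: none
Why: Hydroxyl-directed homogeneous hydrogenation delivers both hydrogens to the tetrasubstituted alkene on the face of the C2 hydroxyl, which is also the face opposite the angular methyl, so C3–H and C3a–H end up cis to the hydroxyl, the isopropyl group cis to the methyl and the ring fusion trans.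

Step 9
Reactants: 14 methyl (2R,3R,3aS,5S,6S,7aS)-2-hydroxy-7a-methyl-6-(2-methyl-1,3-dioxolan-2-yl)-3-(propan-2-yl)octahydro-1H-indene-5-carboxylate
Product: 15 methyl 6-acetyl-2-hydroxy-7a-methyl-3-(propan-2-yl)octahydro-1H-indene-5-carboxylate (stereocentres as in 14)
Conditions: PPTS, acetone/H2O, 50 °C
Reagents that add atoms: water, O
Why: Mild acid-catalysed ketal hydrolysis returns the methyl ketone; C6 is epimerisable but already in the favoured equatorial arrangement.

Step 10
Reactants: 15 methyl 6-acetyl-2-hydroxy-7a-methyl-3-(propan-2-yl)octahydro-1H-indene-5-carboxylate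
Product: 16 methyl 6-acetyl-2-[(tert-butyldimethylsilyl)oxy]-7a-methyl-3-(propan-2-yl)octahydro-1H-indene-5-carboxylate
Conditions: TBSCl, imidazole, DMAP (cat.), DMF, 50 °C
Reagents that add atoms: tert-butyldimethylsilyl chloride, CC(C)(C)[Si](C)(C)Cl
Why: Standard silylation of the secondary alcohol gives an ether that tolerates the organometallic and basic steps ahead.

Step 11
Reactants: 16 methyl 6-acetyl-2-[(tert-butyldimethylsilyl)oxy]-7a-methyl-3-(propan-2-yl)octahydro-1H-indene-5-carboxylate
Product: 17 methyl 2-[(tert-butyldimethylsilyl)oxy]-7a-methyl-3-(propan-2-yl)-6-(prop-1-en-2-yl)octahydro-1H-indene-5-carboxylate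
Conditions: Ph3PCH3Br, KOtBu, THF, 0 °C to rt
Reagents that add atoms: methyltriphenylphosphonium bromide, C[P+](c1ccccc1)(c1ccccc1)c1ccccc1.[Br-]
Why: Wittig methylenation converts the methyl ketone to the isopropenyl group while the ester is left alone, and any epimerisation at C6 returns to the equatorial isomer.

Step 12
Reactants: 17 methyl 2-[(tert-butyldimethylsilyl)oxy]-7a-methyl-3-(propan-2-yl)-6-(prop-1-en-2-yl)octahydro-1H-indene-5-carboxylate
Product: 18 prop-2-en-1-yl 2-[(tert-butyldimethylsilyl)oxy]-7a-methyl-3-(propan-2-yl)-6-(prop-1-en-2-yl)octahydro-1H-indene-5-carboxylate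
Conditions: Ti(OiPr)4 (0.3 equiv), allyl alcohol, 95 °C
Reagents that add atoms: prop-2-en-1-ol, C=CCO
Why: Titanate-catalysed transesterification in the alcohol as solvent exchanges methyl for allyl under near-neutral conditions and installs the second alkene only after the hydrogenation.

Step 13
Reactants: 18 prop-2-en-1-yl 2-[(tert-butyldimethylsilyl)oxy]-7a-methyl-3-(propan-2-yl)-6-(prop-1-en-2-yl)octahydro-1H-indene-5-carboxylate
Product: 19 seven-membered (Z)-lactone fused at C5/C6 of the hydrindane (C5–C(=O)–O–CH2–CH=C(CH3)–C6)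
Conditions: second-generation Hoveyda–Grubbs catalyst (10 mol %), toluene (2 mM), 90 °C
Reagents that add atoms: none
Why: Ring-closing metathesis between the allyl ester and the isopropenyl group, pre-organised by the trans-diequatorial ring-C substituents, should give the trisubstituted alkene, which can only be Z in a seven-membered ring.

Step 14
Reactants: 19 seven-membered (Z)-lactone
Product: 21 1-{2-[(tert-butyldimethylsilyl)oxy]-6-[(2Z)-4-hydroxybut-2-en-2-yl]-7a-methyl-3-(propan-2-yl)octahydro-1H-inden-5-yl}ethan-1-one, via lithium hemiketal alkoxide 20 (not isolated)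
Conditions: MeLi (1.05 equiv), THF, −78 °C; AcOH quench at −78 °C
Reagents that add atoms: methyllithium, [Li]C
Why: Addition of one equivalent of methyllithium to the α-branched lactone gives a tetrahedral alkoxide that survives at low temperature and collapses on quench to the methyl ketone and the free (Z)-allylic alcohol, which differentiates the two carbons of the former lactone.

Step 15
Reactants: 21 hydroxy methyl ketone
Product: 23 1-{2-[(tert-butyldimethylsilyl)oxy]-6-[(2Z)-4-chlorobut-2-en-2-yl]-7a-methyl-3-(propan-2-yl)octahydro-1H-inden-5-yl}ethan-1-one, via alkoxysulfonium chloride 22 (not isolated)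
Conditions: NCS, Me2S, CH2Cl2, −20 to 0 °C
Reagents that add atoms: N-chlorosuccinimide, ClN1C(=O)CCC1=O
Why: Corey–Kim chlorination converts the primary allylic alcohol to the chloride by direct displacement on the alkoxysulfonium salt, without allylic transposition or loss of the Z geometry.

Step 16
Reactants: 23 allylic chloride methyl ketone
Product: 25 1-{2-[(tert-butyldimethylsilyl)oxy]-6-[(2Z)-4-chlorobut-2-en-2-yl]-7a-methyl-3-(propan-2-yl)octahydro-1H-inden-5-yl}ethenyl trifluoromethanesulfonate, via potassium enolate 24 (not isolated)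
Conditions: KHMDS, PhNTf2, THF, −78 °C
Reagents that add atoms: N-phenylbis(trifluoromethanesulfonimide), O=S(=O)(N(c1ccccc1)S(=O)(=O)C(F)(F)F)C(F)(F)F
Why: Kinetic deprotonation at the methyl group (the methine at C5 is hindered) and O-triflation give the terminal alkenyl triflate, and at −78 °C the enolate is trapped faster than it can alkylate the allylic chloride.

Step 17
Reactants: 26 (3aR,6aR)-2,2-dimethyl-3a,6a-dihydro-4H-cyclopenta[d][1,3]dioxol-4-one
Product: 27 2,2,4-trimethyl-3a,6a-dihydro-4H-cyclopenta[d][1,3]dioxol-4-ol (hydroxyl cis to the dioxolane oxygens)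
Conditions: MeLi, THF, −78 °C
Reagents that add atoms: methyllithium, [Li]C
Why: 1,2-Addition to the enone carbonyl from the convex face of the bicycle gives the tertiary allylic alcohol; this centre is removed in the next step.

Step 18
Reactants: 27 2,2,4-trimethyl-3a,6a-dihydro-4H-cyclopenta[d][1,3]dioxol-4-ol
Product: 28 (3aS,6aS)-2,2,6-trimethyl-3a,6a-dihydro-4H-cyclopenta[d][1,3]dioxol-4-one
Conditions: pyridinium chlorochromate C5H5NH[CrO3Cl], 4 Å MS, CH2Cl2, rt
Reagents that add atoms: pyridinium chlorochromate, [O-][Cr](=O)(=O)Cl.c1cc[nH+]cc1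
Why: Babler–Dauben oxidative transposition (chromate ester, allylic shift, oxidation) moves the carbonyl to the far end of the allyl system and leaves the methyl on the β-carbon, with both acetonide stereocentres untouched.

Step 19
Reactants: 28 (3aS,6aS)-2,2,6-trimethyl-3a,6a-dihydro-4H-cyclopenta[d][1,3]dioxol-4-one
Product: 29 dimethyl(phenyl)silyl enol ether of the saturated ketone (6-methyl cis to the dioxolane oxygens)
Conditions: [(Ph3P)CuH]6 (5 mol %), PhMe2SiH, toluene, rt
Reagents that add atoms: dimethyl(phenyl)silane, C[SiH](C)c1ccccc1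
Why: Copper-hydride-catalysed conjugate hydrosilylation delivers hydride to the β-carbon from the convex face and traps the enolate regiospecifically as the silyl enol ether; the new methyl-bearing centre is a relay only and becomes sp2 in the target.

Step 20
Reactants: 29 silyl enol ether of the ring-A ketone; 25 alkenyl triflate allylic chloride
Product: 31 coupled ring-A ketone carrying the (Z)-allyl chain at C5 of the cyclopentanone (chain trans to the ring-A methyl and to the dioxolane), via lithium enolate 30 (not isolated)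
Conditions: MeLi, THF, 0 °C; then 25, DMPU, NaI (cat.), −78 to −20 °C
Reagents that add atoms: none
Why: Cleavage of the silyl enol ether gives the regiodefined lithium enolate, which is alkylated by the allylic chloride on the convex face, anti to the neighbouring methyl, and this sets the ring-A methine that survives into the target.

Step 21
Reactants: 31 coupled ring-A ketone
Product: 33 tetracyclic tertiary allylic alcohol (ring B closed; exocyclic methylene, silyl ether and acetonide in place), via alkenylchromium species 32 (not isolated)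
Conditions: CrCl2 (10 equiv), NiCl2 (10 mol %), DMSO/THF, rt to 50 °C, 2 mM
Reagents that add atoms: none
Why: Intramolecular Nozaki–Hiyama–Kishi reaction, in which nickel-mediated insertion into the alkenyl triflate and transmetalation to trivalent chromium give an alkenylchromium that adds to the α-alkoxy ketone; the tether and the convex face both direct attack to the face of the side chain, so the new carbinol has its hydroxyl cis to the adjacent ring-fusion hydrogen.

Step 22
Reactants: 33 tetracyclic silyl ether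
Product: 34 tetracyclic diol (free ring-D secondary alcohol, tertiary ring-A alcohol, acetonide)
Conditions: TBAF, THF, 50 °C
Reagents that add atoms: none
Why: Fluoride removes the hindered secondary silyl ether while the acetonide, the tertiary allylic alcohol and both alkenes are inert.

Step 23
Reactants: 35 (S)-1-bromo-2-methylbutane; 36 ethyl but-2-ynoate
Product: 40 ethyl (2E,5S)-3,5-dimethylhept-2-enoate, via Grignard reagent 37 (not isolated), via alkylcopper reagent 38 (not isolated), via alkenylcopper adduct 39 (not isolated)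
Conditions: Mg, THF; CuBr·SMe2, −40 °C; 36, −78 °C; NH4Cl
Reagents that add atoms: none
Why: Syn-carbocupration of the ynoate at low temperature followed by protonation places the new alkyl group trans to the ester, giving the (E)-enoate, and the (S) centre of the bromide is not touched.

Step 24
Reactants: 40 ethyl (2E,5S)-3,5-dimethylhept-2-enoate
Product: 41 (2E,5S)-3,5-dimethylhept-2-en-1-ol
Conditions: i-Bu2AlH, CH2Cl2, −78 °C
Reagents that add atoms: none
Why: 1,2-Reduction of the enoate by the aluminium hydride gives the allylic alcohol with the alkene geometry retained.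

Step 25
Reactants: 41 (2E,5S)-3,5-dimethylhept-2-en-1-ol
Product: 42 {(2R,3R)-3-methyl-3-[(2S)-2-methylbutyl]oxiran-2-yl}methanol
Conditions: Ti(OiPr)4, D-(−)-diethyl tartrate, t-BuOOH, 4 Å MS, CH2Cl2, −20 °C
Reagents that add atoms: tert-butyl hydroperoxide, CC(C)(C)OO
Why: Sharpless asymmetric epoxidation of the trisubstituted (E)-allylic alcohol with the D-tartrate gives the (2R,3R)-epoxide under reagent control, by analogy with geraniol.

Step 26
Reactants: 42 {(2R,3R)-3-methyl-3-[(2S)-2-methylbutyl]oxiran-2-yl}methanol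
Product: 43 (3R,5S)-3,5-dimethylheptane-1,3-diol
Conditions: NaAlH2(OCH2CH2OMe)2, THF, 0 °C
Reagents that add atoms: none
Why: Alkoxide-directed hydride delivery opens the 2,3-epoxy alcohol at C2, so the tertiary C3–O bond and its configuration are retained in the 1,3-diol.

Step 27
Reactants: 43 (3R,5S)-3,5-dimethylheptane-1,3-diol
Product: 44 (3R,5S)-3-hydroxy-3,5-dimethylheptanoic acid
Conditions: TEMPO (cat.), PhI(OAc)2, MeCN/H2O, rt
Reagents that add atoms: water, O
Why: Oxoammonium-mediated oxidation converts the primary alcohol through the aldehyde hydrate to the acid while the tertiary alcohol cannot be oxidised.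

Step 28
Reactants: 44 (3R,5S)-3-hydroxy-3,5-dimethylheptanoic acid
Product: 46 (3R,5S)-3,5-dimethyl-3-[(triethylsilyl)oxy]heptanoic acid, via silyl ester 45 (not isolated)
Conditions: Et3SiOTf, 2,6-lutidine, CH2Cl2, 0 °C; then K2CO3, MeOH/H2O
Reagents that add atoms: triethylsilyl triflate, CC[Si](CC)(CC)OS(=O)(=O)C(F)(F)F
Why: Exhaustive silylation followed by selective methanolysis of the labile silyl ester leaves the tertiary silyl ether, which blocks β-lactone formation and self-acylation during the esterification.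

Step 29
Reactants: 34 tetracyclic diol; 46 (3R,5S)-3,5-dimethyl-3-[(triethylsilyl)oxy]heptanoic acid
Product: 48 ring-D ester of 34 (silyl ether and acetonide still in place), via mixed anhydride 47 (not isolated)
Conditions: 2,4,6-trichlorobenzoyl chloride, Et3N, THF; then 34, DMAP, toluene, 40 °C
Reagents that add atoms: none
Why: Yamaguchi esterification acylates the hindered secondary ring-D alcohol with retention at the carbinol carbon, and the tertiary ring-A alcohol is too hindered to compete.

Step 30
Reactants: 48 protected ester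
Product: 49 tetraol ester (ring-A cis-diol, ring-A tertiary alcohol and side-chain tertiary alcohol free)
Conditions: CF3CO2H/H2O/THF, 0 °C to rt
Reagents that add atoms: none
Why: Aqueous acid hydrolyses the acetonide and the tertiary silyl ether in one operation, while the ester and the tertiary allylic alcohol (deactivated towards ionisation by the neighbouring oxygenated carbon) should survive.

Step 31
Reactants: 49 tetraol ester
Product: 51 CNP0110944.3, via diketone tautomer 50 (not isolated)
Conditions: DMSO, (CF3CO)2O, CH2Cl2, −78 °C; Et3N, to 0 °C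
Reagents that add atoms: none
Why: Swern-type oxidation of both secondary alcohols of the vicinal diol gives the 1,2-diketone without C–C cleavage, and this can enolise only towards the methyl-bearing carbon (the other α-carbon is quaternary), so it should tautomerise to the diosphenol of the target and erase the relay methyl stereocentre.

**Compound list**

1 | 3-methylbut-3-en-2-one | CC(=O)C(C)=C | starting material
2 | 2-[(tert-butyldimethylsilyl)oxy]-3-methylbuta-1,3-diene | C=C(O[Si](C)(C)C(C)(C)C)C(C)=C | intermediate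
3 | methyl (E)-4-oxopent-2-enoate | COC(=O)/C=C/C(C)=O | starting material
4 | methyl (1S,6S)-6-acetyl-3-[(tert-butyldimethylsilyl)oxy]-4-methylcyclohex-3-ene-1-carboxylate | COC(=O)[C@H]1CC(O[Si](C)(C)C(C)(C)C)=C(C)C[C@@H]1C(C)=O | intermediate
5 | methyl 4-acetyl-1-[(tert-butyldimethylsilyl)oxy]-6-methylbicyclo[4.1.0]heptane-3-carboxylate (CH2 cis to acetyl, trans to ester) | COC(=O)[C@H]2C[C@]3(O[Si](C)(C)C(C)(C)C)C[C@]3(C)C[C@@H]2C(C)=O | intermediate
6 | methyl 4-acetyl-1-hydroxy-6-methylbicyclo[4.1.0]heptane-3-carboxylate | COC(=O)[C@H]2C[C@]3(O)C[C@]3(C)C[C@@H]2C(C)=O | intermediate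
7 | 3-methylbutanoyl chloride | CC(C)CC(=O)Cl | starting material
8 | zinc homoenolate (β-ethylzinciomethyl ketone from 6) | COC(=O)[C@H]2CC(=O)[C@](C)(C[Zn]CC)C[C@@H]2C(C)=O | intermediate
9 | triketone, methyl 2-acetyl-4-methyl-4-(4-methyl-2-oxopentyl)-5-oxocyclohexane-1-carboxylate | COC(=O)[C@H]2CC(=O)[C@](C)(CC(=O)CC(C)C)C[C@@H]2C(C)=O | intermediate
10 | aldol adduct (3a-hydroxy hydrindanone; two new centres undefined) | COC(=O)[C@H]2CC3(O)C(C(C)C)C(=O)C[C@]3(C)C[C@@H]2C(C)=O | intermediate
11 | methyl (5S,6S,7aS)-6-acetyl-7a-methyl-2-oxo-3-(propan-2-yl)-2,4,5,6,7,7a-hexahydro-1H-indene-5-carboxylate | COC(=O)[C@H]2CC3=C(C(C)C)C(=O)C[C@]3(C)C[C@@H]2C(C)=O | intermediate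
12 | methyl (5S,6S,7aS)-7a-methyl-6-(2-methyl-1,3-dioxolan-2-yl)-2-oxo-3-(propan-2-yl)-2,4,5,6,7,7a-hexahydro-1H-indene-5-carboxylate | COC(=O)[C@H]2CC3=C(C(C)C)C(=O)C[C@]3(C)C[C@@H]2C1(C)OCCO1 | intermediate
13 | methyl (2R,5S,6S,7aS)-2-hydroxy-7a-methyl-6-(2-methyl-1,3-dioxolan-2-yl)-3-(propan-2-yl)-2,4,5,6,7,7a-hexahydro-1H-indene-5-carboxylate | COC(=O)[C@H]2CC3=C(C(C)C)[C@H](O)C[C@]3(C)C[C@@H]2C1(C)OCCO1 | intermediate
14 | methyl (2R,3R,3aS,5S,6S,7aS)-2-hydroxy-7a-methyl-6-(2-methyl-1,3-dioxolan-2-yl)-3-(propan-2-yl)octahydro-1H-indene-5-carboxylate | COC(=O)[C@H]2C[C@H]3[C@@H](C(C)C)[C@H](O)C[C@]3(C)C[C@@H]2C1(C)OCCO1 | intermediate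
15 | methyl 6-acetyl-2-hydroxy-7a-methyl-3-(propan-2-yl)octahydro-1H-indene-5-carboxylate (stereocentres as in 14) | COC(=O)[C@H]2C[C@H]3[C@@H](C(C)C)[C@H](O)C[C@]3(C)C[C@@H]2C(C)=O | intermediate
16 | tert-butyldimethylsilyl ether of 15 | COC(=O)[C@H]2C[C@H]3[C@@H](C(C)C)[C@H](O[Si](C)(C)C(C)(C)C)C[C@]3(C)C[C@@H]2C(C)=O | intermediate
17 | methyl 2-[(tert-butyldimethylsilyl)oxy]-7a-methyl-3-(propan-2-yl)-6-(prop-1-en-2-yl)octahydro-1H-indene-5-carboxylate | COC(=O)[C@H]2C[C@H]3[C@@H](C(C)C)[C@H](O[Si](C)(C)C(C)(C)C)C[C@]3(C)C[C@@H]2C(C)=C | intermediate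
18 | allyl ester corresponding to 17 | C=CCOC(=O)[C@H]2C[C@H]3[C@@H](C(C)C)[C@H](O[Si](C)(C)C(C)(C)C)C[C@]3(C)C[C@@H]2C(C)=C | intermediate
19 | seven-membered (Z)-lactone fused at C5/C6 | O=C1[C@H]2C[C@H]3[C@@H](C(C)C)[C@H](O[Si](C)(C)C(C)(C)C)C[C@]3(C)C[C@@H]2/C(C)=C\CO1 | intermediate
20 | lithium hemiketal alkoxide (methyl adduct of 19) | CC1([O-])[C@H]2C[C@H]3[C@@H](C(C)C)[C@H](O[Si](C)(C)C(C)(C)C)C[C@]3(C)C[C@@H]2/C(C)=C\CO1.[Li+] | intermediate
21 | hydroxy methyl ketone with (Z)-4-hydroxybut-2-en-2-yl group at C6 | CC(=O)[C@H]2C[C@H]3[C@@H](C(C)C)[C@H](O[Si](C)(C)C(C)(C)C)C[C@]3(C)C[C@@H]2/C(C)=C\CO | intermediate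
22 | alkoxydimethylsulfonium chloride of 21 | CC(=O)[C@H]2C[C@H]3[C@@H](C(C)C)[C@H](O[Si](C)(C)C(C)(C)C)C[C@]3(C)C[C@@H]2/C(C)=C\CO[S+](C)C.[Cl-] | intermediate
23 | (Z)-allylic chloride methyl ketone | CC(=O)[C@H]2C[C@H]3[C@@H](C(C)C)[C@H](O[Si](C)(C)C(C)(C)C)C[C@]3(C)C[C@@H]2/C(C)=C\CCl | intermediate
24 | potassium enolate of 23 (terminal) | C=C([O-])[C@H]2C[C@H]3[C@@H](C(C)C)[C@H](O[Si](C)(C)C(C)(C)C)C[C@]3(C)C[C@@H]2/C(C)=C\CCl.[K+] | intermediate
25 | alkenyl triflate (Z)-allylic chloride | C=C(OS(=O)(=O)C(F)(F)F)[C@H]2C[C@H]3[C@@H](C(C)C)[C@H](O[Si](C)(C)C(C)(C)C)C[C@]3(C)C[C@@H]2/C(C)=C\CCl | intermediate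
26 | (3aR,6aR)-2,2-dimethyl-3a,6a-dihydro-4H-cyclopenta[d][1,3]dioxol-4-one | O=C1C=C[C@H]2OC(C)(C)O[C@@H]12 | starting material
27 | 2,2,4-trimethyl-3a,6a-dihydro-4H-cyclopenta[d][1,3]dioxol-4-ol (OH cis to dioxolane oxygens) | C[C@]1(O)C=C[C@H]2OC(C)(C)O[C@@H]12 | intermediate
28 | (3aS,6aS)-2,2,6-trimethyl-3a,6a-dihydro-4H-cyclopenta[d][1,3]dioxol-4-one | CC1=CC(=O)[C@H]2OC(C)(C)O[C@@H]12 | intermediate
29 | dimethyl(phenyl)silyl enol ether of the 6-methyl ketone (methyl cis to dioxolane oxygens) | C[C@H]1C=C(O[Si](C)(C)c2ccccc2)[C@H]3OC(C)(C)O[C@@H]13 | intermediate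
30 | lithium enolate from 29 | C[C@H]1C=C([O-])[C@H]2OC(C)(C)O[C@@H]12.[Li+] | intermediate
31 | coupled ring-A ketone with alkenyl triflate | C=C(OS(=O)(=O)C(F)(F)F)[C@H]2C[C@H]3[C@@H](C(C)C)[C@H](O[Si](C)(C)C(C)(C)C)C[C@]3(C)C[C@@H]2/C(C)=C\C[C@H]4[C@H](C)[C@@H]5OC(C)(C)O[C@@H]5C4=O | intermediate
32 | alkenylchromium dichloride from 31 | C=C([Cr](Cl)Cl)[C@H]2C[C@H]3[C@@H](C(C)C)[C@H](O[Si](C)(C)C(C)(C)C)C[C@]3(C)C[C@@H]2/C(C)=C\C[C@H]4[C@H](C)[C@@H]5OC(C)(C)O[C@@H]5C4=O | intermediate
33 | tetracyclic tertiary allylic alcohol (silyl ether, acetonide) | C=C1[C@H]2C[C@H]3[C@@H](C(C)C)[C@H](O[Si](C)(C)C(C)(C)C)C[C@]3(C)C[C@@H]2/C(C)=C\C[C@H]4[C@H](C)[C@@H]5OC(C)(C)O[C@@H]5[C@@]14O | intermediate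
34 | tetracyclic diol (acetonide) | C=C1[C@H]2C[C@H]3[C@@H](C(C)C)[C@H](O)C[C@]3(C)C[C@@H]2/C(C)=C\C[C@H]4[C@H](C)[C@@H]5OC(C)(C)O[C@@H]5[C@@]14O | intermediate
35 | (S)-1-bromo-2-methylbutane | CC[C@H](C)CBr | starting material
36 | ethyl but-2-ynoate | CC#CC(=O)OCC | starting material
37 | (S)-2-methylbutylmagnesium bromide | CC[C@H](C)C[Mg]Br | intermediate
38 | (S)-2-methylbutylcopper | CC[C@H](C)C[Cu] | intermediate
39 | alkenylcopper adduct (copper cis to the new alkyl group) | CC[C@H](C)C/C(C)=C(\[Cu])C(=O)OCC | intermediate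
40 | ethyl (2E,5S)-3,5-dimethylhept-2-enoate | CC[C@H](C)C/C(C)=C/C(=O)OCC | intermediate
41 | (2E,5S)-3,5-dimethylhept-2-en-1-ol | CC[C@H](C)C/C(C)=C/CO | intermediate
42 | {(2R,3R)-3-methyl-3-[(2S)-2-methylbutyl]oxiran-2-yl}methanol | CC[C@H](C)C[C@@]1(C)O[C@@H]1CO | intermediate
43 | (3R,5S)-3,5-dimethylheptane-1,3-diol | CC[C@H](C)C[C@@](C)(O)CCO | intermediate
44 | (3R,5S)-3-hydroxy-3,5-dimethylheptanoic acid | CC[C@H](C)C[C@@](C)(O)CC(=O)O | intermediate
45 | triethylsilyl (3R,5S)-3,5-dimethyl-3-[(triethylsilyl)oxy]heptanoate | CC[C@H](C)C[C@@](C)(O[Si](CC)(CC)CC)CC(=O)O[Si](CC)(CC)CC | intermediate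
46 | (3R,5S)-3,5-dimethyl-3-[(triethylsilyl)oxy]heptanoic acid | CC[C@H](C)C[C@@](C)(O[Si](CC)(CC)CC)CC(=O)O | intermediate
47 | mixed anhydride of 46 with 2,4,6-trichlorobenzoic acid | CC[C@H](C)C[C@@](C)(O[Si](CC)(CC)CC)CC(=O)OC(=O)c1c(Cl)cc(Cl)cc1Cl | intermediate
48 | ring-D ester (silyl ether, acetonide) | C=C1[C@H]2C[C@H]3[C@@H](C(C)C)[C@H](OC(=O)C[C@](C)(O[Si](CC)(CC)CC)C[C@@H](C)CC)C[C@]3(C)C[C@@H]2/C(C)=C\C[C@H]4[C@H](C)[C@@H]5OC(C)(C)O[C@@H]5[C@@]14O | intermediate
49 | tetraol ester | C=C1[C@H]2C[C@H]3[C@@H](C(C)C)[C@H](OC(=O)C[C@](C)(O)C[C@@H](C)CC)C[C@]3(C)C[C@@H]2/C(C)=C\C[C@H]4[C@H](C)[C@H](O)[C@H](O)[C@@]14O | intermediate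
50 | 1,2-diketone tautomer of the target | C=C1[C@H]2C[C@H]3[C@@H](C(C)C)[C@H](OC(=O)C[C@](C)(O)C[C@@H](C)CC)C[C@]3(C)C[C@@H]2/C(C)=C\C[C@H]4[C@H](C)C(=O)C(=O)[C@@]14O | intermediate
51 | CNP0110944.3 | C=C1[C@H]2C[C@H]3[C@@H](C(C)C)[C@H](OC(=O)C[C@](C)(O)C[C@@H](C)CC)C[C@]3(C)C[C@@H]2/C(C)=C\C[C@H]2C(C)=C(O)C(=O)[C@@]12O | target

**Step count**

Total: 31 steps. Longest linear sequence: 22 steps (steps 1–16, 20–22, 29–31).

**Steps most likely to fail and fallbacks**

Step 21. The alkenylchromium may be protonated or reduced faster than it adds to the hindered ring-A ketone, and the eight-membered closure is slowed by transannular strain. The fallback replaces the triflate by an iodide and closes the ring by halogen–lithium exchange. It sets out from 21: hydrazine hydrate and Et3N in EtOH give the hydrazone F1, and I2 with tetramethylguanidine (Barton vinyl iodide synthesis) gives the 2-iodoalkene alcohol F2. Corey–Kim chlorination gives the iodo allylic chloride F3, and alkylation of enolate 30 as in step 20 gives the iodo ketone F4. t-BuLi (2.1 equiv) in THF/pentane at −100 °C generates the alkenyllithium F5, which adds to the ketone from the same face and returns to the route at 33.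

Step 3. Methylene transfer may show poor facial discrimination, because the two faces of the enol ether differ only by remote equatorial groups. The fallback sets the quaternary centre by stereoelectronically controlled axial attack instead. It sets out from 2 and 3: the Diels–Alder reaction of step 2 with the antipodal catalyst gives the enantiomeric adduct F6. A Mukaiyama aldol reaction with aqueous formaldehyde (Sc(OTf)3 cat., THF/H2O) adds the hydroxymethyl group axially, anti to the acetyl-bearing carbon, to give the hydroxymethyl ketone F7 with the quaternary centre as in 9. I2, PPh3 and imidazole give the iodide F8; zinc dust and LiCl in THF give the zinc homoenolate F9; Pd(PPh3)4 and 7 give the triketone F10. NaOMe in MeOH then effects the aldol condensation to the diaxial hydrindenone F11 and epimerises C5 and C6 (both α to carbonyl groups) to the diequatorial isomer, returning to the route at 11.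

Step 13. Ring closure may be slow because the ester prefers the extended conformation and the 1,1-disubstituted alkene engages sluggishly, so oligomers form by cross-metathesis. The fallback builds the Z-alkene by syn-carbocupration of an ynoate. It sets out from 16: LDA and ClP(O)(OEt)2 give the enol phosphate F12, and further LDA eliminates to the terminal alkyne F13. MeNHOMe·HCl with i-PrMgCl gives the Weinreb amide F14; LDA then ClCO2Me gives the ynoate F15; Me2CuLi at −78 °C adds syn to give the (Z)-enoate F16. MeMgBr converts the amide to the methyl ketone F17; KHMDS and PhNTf2 give the alkenyl triflate F18; i-Bu2AlH at −78 °C gives the allylic alcohol F19. Corey–Kim chlorination as in step 15 returns to the route at 25.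

**Further compounds**

F1 | step 21 | hydrazone of 21 | CC(=NN)[C@H]2C[C@H]3[C@@H](C(C)C)[C@H](O[Si](C)(C)C(C)(C)C)C[C@]3(C)C[C@@H]2/C(C)=C\CO
F2 | step 21 | 2-iodoalkene allylic alcohol | C=C(I)[C@H]2C[C@H]3[C@@H](C(C)C)[C@H](O[Si](C)(C)C(C)(C)C)C[C@]3(C)C[C@@H]2/C(C)=C\CO
F3 | step 21 | 2-iodoalkene allylic chloride | C=C(I)[C@H]2C[C@H]3[C@@H](C(C)C)[C@H](O[Si](C)(C)C(C)(C)C)C[C@]3(C)C[C@@H]2/C(C)=C\CCl
F4 | step 21 | coupled ring-A ketone with alkenyl iodide | C=C(I)[C@H]2C[C@H]3[C@@H](C(C)C)[C@H](O[Si](C)(C)C(C)(C)C)C[C@]3(C)C[C@@H]2/C(C)=C\C[C@H]4[C@H](C)[C@@H]5OC(C)(C)O[C@@H]5C4=O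
F5 | step 21 | alkenyllithium from F4 | C=C([Li])[C@H]2C[C@H]3[C@@H](C(C)C)[C@H](O[Si](C)(C)C(C)(C)C)C[C@]3(C)C[C@@H]2/C(C)=C\C[C@H]4[C@H](C)[C@@H]5OC(C)(C)O[C@@H]5C4=O
F6 | step 3 | methyl (1R,6R)-6-acetyl-3-[(tert-butyldimethylsilyl)oxy]-4-methylcyclohex-3-ene-1-carboxylate | COC(=O)[C@@H]1CC(O[Si](C)(C)C(C)(C)C)=C(C)C[C@H]1C(C)=O
F7 | step 3 | methyl 2-acetyl-4-(hydroxymethyl)-4-methyl-5-oxocyclohexane-1-carboxylate | COC(=O)[C@@H]2CC(=O)[C@](C)(CO)C[C@H]2C(C)=O
F8 | step 3 | methyl 2-acetyl-4-(iodomethyl)-4-methyl-5-oxocyclohexane-1-carboxylate | COC(=O)[C@@H]2CC(=O)[C@](C)(CI)C[C@H]2C(C)=O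
F9 | step 3 | iodozinc homoenolate from F8 | COC(=O)[C@@H]2CC(=O)[C@](C)(C[Zn]I)C[C@H]2C(C)=O
F10 | step 3 | triketone, C1/C2 epimer of 9 | COC(=O)[C@@H]2CC(=O)[C@](C)(CC(=O)CC(C)C)C[C@H]2C(C)=O
F11 | step 3 | hydrindenone, C5/C6 epimer of 11 | COC(=O)[C@@H]2CC3=C(C(C)C)C(=O)C[C@]3(C)C[C@H]2C(C)=O
F12 | step 13 | enol diethyl phosphate of 16 | COC(=O)[C@H]2C[C@H]3[C@@H](C(C)C)[C@H](O[Si](C)(C)C(C)(C)C)C[C@]3(C)C[C@@H]2C(=C)OP(=O)(OCC)OCC
F13 | step 13 | terminal alkyne methyl ester | COC(=O)[C@H]2C[C@H]3[C@@H](C(C)C)[C@H](O[Si](C)(C)C(C)(C)C)C[C@]3(C)C[C@@H]2C#C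
F14 | step 13 | terminal alkyne Weinreb amide | CON(C)C(=O)[C@H]2C[C@H]3[C@@H](C(C)C)[C@H](O[Si](C)(C)C(C)(C)C)C[C@]3(C)C[C@@H]2C#C
F15 | step 13 | ynoate Weinreb amide | CON(C)C(=O)[C@H]2C[C@H]3[C@@H](C(C)C)[C@H](O[Si](C)(C)C(C)(C)C)C[C@]3(C)C[C@@H]2C#CC(=O)OC
F16 | step 13 | (Z)-enoate Weinreb amide | CON(C)C(=O)[C@H]2C[C@H]3[C@@H](C(C)C)[C@H](O[Si](C)(C)C(C)(C)C)C[C@]3(C)C[C@@H]2/C(C)=C\C(=O)OC
F17 | step 13 | (Z)-enoate methyl ketone | CC(=O)[C@H]2C[C@H]3[C@@H](C(C)C)[C@H](O[Si](C)(C)C(C)(C)C)C[C@]3(C)C[C@@H]2/C(C)=C\C(=O)OC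
F18 | step 13 | (Z)-enoate alkenyl triflate | C=C(OS(=O)(=O)C(F)(F)F)[C@H]2C[C@H]3[C@@H](C(C)C)[C@H](O[Si](C)(C)C(C)(C)C)C[C@]3(C)C[C@@H]2/C(C)=C\C(=O)OC
F19 | step 13 | (Z)-allylic alcohol alkenyl triflate | C=C(OS(=O)(=O)C(F)(F)F)[C@H]2C[C@H]3[C@@H](C(C)C)[C@H](O[Si](C)(C)C(C)(C)C)C[C@]3(C)C[C@@H]2/C(C)=C\CO
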